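**Plan**

- Retrosynthesis: the enal is taken back to the isopropenyl methyl group (allylic C–H oxidation), and the C3 isovalerate and the benzylic acetate to their alcohols. The ring bond C2–C3 is then cut as a carbonyl allylation, and the open chain is cut at the enol ether bond O1–C2 (phenol plus vinyl iodide), at the allylic C–B bond and at the aryl–CHO bond.
- Enabling feature: C2 (the ring CH on O1) and C3 (the benzylic carbinol CH) are adjacent, trans, oxygen-bearing stereocentres, and C2 carries the alkene carbon C1' with its terminal CH2. This is the pattern left when the γ-carbon of an (E)-γ-aryloxyallylboron adds to an ortho formyl group.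
- Forward order: 4-hydroxyacetophenone is ortho-formylated and the aldehyde masked. The phenol is O-vinylated with an (E)-iodoalkene made from propargyl alcohol, the ketone is reduced and acetylated, and the allylic acetate is exchanged for Bpin. The aldehyde is then released and the dihydrofuran ring (the only ring formed) is closed; esterification and allylic oxidation finish the route.
- Stereochemistry: the benzylic S centre comes from RuCl[(S,S)-TsDPEN](p-cymene) transfer hydrogenation. C3 (S) comes from the chiral phosphoric acid in the ring closure, and C2 (R, trans to C3) from the E enol ether geometry through the chair transition state.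

Key step: step 10

Remark: (R)-TRIP, (R)-3,3'-bis(2,4,6-triisopropylphenyl)-1,1'-binaphthyl-2,2'-diyl hydrogen phosphate, is chosen on the assumption that it directs the allyl unit to the Re face of the tethered formyl group (which here gives 3S), as it does in intermolecular allylborations of aryl aldehydes; if the sense were opposite, (S)-TRIP would be used.

**Route**

Step 1
Reactants: 1 propargyl alcohol (prop-2-yn-1-ol)
Product: 3 (E)-3-iodo-2-methylprop-2-en-1-ol, via alkenylalane 2 (not isolated)
Conditions: AlMe3 (3 equiv), Cp2ZrCl2 (0.25 equiv), CH2Cl2, 0 °C to rt; then I2, THF, −30 to 0 °C; aq. K2CO3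
Reagents that add atoms: trimethylaluminium, C[Al](C)C; iodine, II
Why: Negishi zirconium-catalysed carboalumination adds methyl and aluminium syn across the alkyne with methyl on the internal carbon, and iodinolysis of the C–Al bond with retention should give the E vinyl iodide (iodine trans to CH2OH).

Step 2
Reactants: 3 (E)-3-iodo-2-methylprop-2-en-1-ol
Product: 4 (E)-3-iodo-2-methylprop-2-en-1-yl acetate
Conditions: Ac2O, pyridine, DMAP (5 mol%), CH2Cl2, 0 °C to rt
Reagents that add atoms: acetic anhydride, CC(=O)OC(C)=O
Why: DMAP-catalysed O-acetylation of a primary alcohol; the acetate masks the hydroxyl during the coupling and later serves as the leaving group for borylation.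

Step 3
Reactants: 5 4-hydroxyacetophenone
Product: 6 5-acetyl-2-hydroxybenzaldehyde
Conditions: hexamethylenetetramine (1.1 equiv), CF3CO2H, 90 °C; then 3 M aq. HCl, rt
Reagents that add atoms: hexamethylenetetramine, C1N2CN3CN1CN(C2)C3; water, O
Why: Duff ortho-formylation in trifluoroacetic acid tolerates electron-poor phenols; the para position is blocked, so the iminium electrophile attacks ortho to the hydroxyl, and one equivalent of the amine limits diformylation.

Step 4
Reactants: 6 5-acetyl-2-hydroxybenzaldehyde
Product: 7 1-[3-(1,3-dioxolan-2-yl)-4-hydroxyphenyl]ethan-1-one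
Conditions: HOCH2CH2OH (1.5 equiv), p-TsOH·H2O (2 mol%), toluene, reflux, Dean–Stark; Et3N quench
Reagents that add atoms: ethylene glycol, OCCO
Why: Acid-catalysed acetalisation with azeotropic removal of water is much faster at the aldehyde than at the conjugated aryl methyl ketone, so only the formyl group is masked, which prevents Claisen–Schmidt condensation with the acetyl group under the basic coupling that follows.

Step 5
Reactants: 7 1-[3-(1,3-dioxolan-2-yl)-4-hydroxyphenyl]ethan-1-one; 4 (E)-3-iodo-2-methylprop-2-en-1-yl acetate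
Product: 8 (E)-3-[4-acetyl-2-(1,3-dioxolan-2-yl)phenoxy]-2-methylprop-2-en-1-yl acetate
Conditions: CuI (10 mol%), N,N-dimethylglycine·HCl (30 mol%), Cs2CO3 (2.5 equiv), 1,4-dioxane, 90 °C
Reagents that add atoms: none
Why: Ullmann-type CuI-catalysed C–O coupling of a phenoxide with a vinyl iodide proceeds with retention of alkene geometry, and it is placed before the benzylic oxygen is introduced so that no para-hydroxybenzyl ester (a quinone methide precursor) ever meets base.

Step 6
Reactants: 8 (E)-3-[4-acetyl-2-(1,3-dioxolan-2-yl)phenoxy]-2-methylprop-2-en-1-yl acetate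
Product: 9 (E)-3-{2-(1,3-dioxolan-2-yl)-4-[(S)-1-hydroxyethyl]phenoxy}-2-methylprop-2-en-1-yl acetate
Conditions: RuCl[(S,S)-TsDPEN](p-cymene) (1 mol%), HCO2H/Et3N (1:2), DMF, 30 °C
Reagents that add atoms: none
Why: Noyori asymmetric transfer hydrogenation of an aryl methyl ketone with the (S,S)-ligand gives the (S)-carbinol, as established for acetophenones; the outer-sphere hydride transfer leaves the enol ether, the ester and the acetal alone, and the amine-rich medium protects the acetal.

Step 7
Reactants: 9 (E)-3-{2-(1,3-dioxolan-2-yl)-4-[(S)-1-hydroxyethyl]phenoxy}-2-methylprop-2-en-1-yl acetate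
Product: 10 (S)-1-{4-[(E)-3-acetoxy-2-methylprop-1-en-1-yloxy]-3-(1,3-dioxolan-2-yl)phenyl}ethyl acetate
Conditions: Ac2O (1.5 equiv), Et3N, DMAP (5 mol%), CH2Cl2, 0 °C
Reagents that add atoms: acetic anhydride, CC(=O)OC(C)=O
Why: DMAP-catalysed acetylation under basic conditions acylates the benzylic oxygen without ionising the C–O bond, so the S configuration is kept; any allylic alcohol freed by acetate loss in steps 5 or 6 is re-acetylated at the same time.

Step 8
Reactants: 10 (S)-1-{4-[(E)-3-acetoxy-2-methylprop-1-en-1-yloxy]-3-(1,3-dioxolan-2-yl)phenyl}ethyl acetate; 11 bis(pinacolato)diboron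
Product: 12 (S)-1-{3-(1,3-dioxolan-2-yl)-4-[(E)-2-methyl-3-(4,4,5,5-tetramethyl-1,3,2-dioxaborolan-2-yl)prop-1-en-1-yloxy]phenyl}ethyl acetate
Conditions: Pd2(dba)3 (2.5 mol%), DMSO, 50 °C
Reagents that add atoms: bis(pinacolato)diboron (compound 11), CC1(C)OB(OC1(C)C)B1OC(C)(C)C(C)(C)O1
Why: Miyaura borylation of an allylic acetate: ligand-free zerovalent palladium ionises only the allylic ester, the acetate-bound π-allylpalladium transmetalates with the diboron and reductive elimination places boron on the unsubstituted terminus; the syn π-allyl isomer that arises from the E acetate is also the thermodynamically preferred one, so the E enol ether should persist.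

Step 9
Reactants: 12 (S)-1-{3-(1,3-dioxolan-2-yl)-4-[(E)-2-methyl-3-(4,4,5,5-tetramethyl-1,3,2-dioxaborolan-2-yl)prop-1-en-1-yloxy]phenyl}ethyl acetate
Product: 13 (S)-1-{3-formyl-4-[(E)-2-methyl-3-(4,4,5,5-tetramethyl-1,3,2-dioxaborolan-2-yl)prop-1-en-1-yloxy]phenyl}ethyl acetate
Conditions: 0.5 M aq. HCl/THF (1:4), 0 °C; cold aq. NaHCO3; cold toluene extraction, Na2SO4; solution used at once without purification
Reagents that add atoms: water, O
Why: Acid-catalysed hydrolysis of an aryl 1,3-dioxolane with an ortho oxygen donor is orders of magnitude faster than protonation of the aryl enol ether or protodeboronation of the allyl boronate, so brief cold dilute acid should free the aldehyde, which is kept cold to hold back uncatalysed ring closure.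

Step 10
Reactants: 13 (S)-1-{3-formyl-4-[(E)-2-methyl-3-(4,4,5,5-tetramethyl-1,3,2-dioxaborolan-2-yl)prop-1-en-1-yloxy]phenyl}ethyl acetate
Product: 15 (S)-1-[(2R,3S)-3-hydroxy-2-(prop-1-en-2-yl)-2,3-dihydrobenzofuran-5-yl]ethyl acetate, via pinacol borate 14 (not isolated)
Conditions: (R)-TRIP (10 mol%), 4 Å MS, toluene, −40 to −20 °C; then aq. NaHCO3
Reagents that add atoms: none
Why: The phosphoric acid hydrogen-bonds to a pinacolate oxygen, boron binds the aldehyde oxygen, and the γ-carbon (the oxygen-bearing alkene CH) adds to the carbonyl through a six-membered chair of B, O, C(carbonyl), Cγ, Cβ and Cα; the allylic transposition leaves the isopropenyl group on C2 and gives borate 14, which is hydrolysed on work-up. The closest known reactions are the thermal ring-closing allylboration of ω-formyl (E)-γ-alkoxyallylboronates to trans-2-alkenyl-3-hydroxy oxacycles and the chiral phosphoric acid-catalysed allylboration of aryl aldehydes with pinacol allyl- and γ-alkoxyallylboronates. The dihydrofuran ring closes by C2–C3 bond formation in a 5-exo-trig attack on the formyl group, with the new five-membered ring trans-fused to the chair. C3 is set by the catalyst, (R)-TRIP being expected to direct attack to the Re face of the aldehyde, which corresponds to 3S. C2 is set by the E enol ether geometry, which places the aryloxy oxygen equatorial next to the equatorial aryl group and so gives the anti (2,3-trans) relationship, 2R once C3 is S. The step needs catalyst control over both the remote benzylic centre and the uncatalysed closure; the E geometry of the substrate secures trans, and the low reactivity of a pinacol boronate toward an electron-rich aryl aldehyde at −40 °C, with 13 generated cold, is meant to leave the catalysed path dominant.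

Step 11
Reactants: 15 (S)-1-[(2R,3S)-3-hydroxy-2-(prop-1-en-2-yl)-2,3-dihydrobenzofuran-5-yl]ethyl acetate
Product: 16 (2R,3S)-5-[(S)-1-acetoxyethyl]-2-(prop-1-en-2-yl)-2,3-dihydrobenzofuran-3-yl 3-methylbutanoate
Conditions: 3-methylbutanoyl chloride (1.3 equiv), pyridine, DMAP (10 mol%), CH2Cl2, 0 °C
Reagents that add atoms: 3-methylbutanoyl chloride, CC(C)CC(Cl)=O
Why: Nucleophile-catalysed esterification of the secondary C3 alcohol with an acid chloride occurs at oxygen under basic conditions, so neither C2 nor C3 is touched and the trans configuration is kept.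

Step 12
Reactants: 16 (2R,3S)-5-[(S)-1-acetoxyethyl]-2-(prop-1-en-2-yl)-2,3-dihydrobenzofuran-3-yl 3-methylbutanoate
Product: 17 (2R,3S)-5-[(S)-1-acetoxyethyl]-2-(3-hydroxyprop-1-en-2-yl)-2,3-dihydrobenzofuran-3-yl 3-methylbutanoate
Conditions: SeO2 (0.5 equiv), t-BuOOH (3 equiv, in decane), CH2Cl2, 0 °C to rt; crude product (with any enal already formed) taken on
Reagents that add atoms: selenium dioxide, O=[Se]=O; tert-butyl hydroperoxide, CC(C)(C)OO
Why: Sharpless catalytic SeO2/t-BuOOH allylic oxidation (ene reaction, then 2,3-sigmatropic shift) of a 1,1-disubstituted alkene attacks the methyl group in preference to the oxygen-bearing C2 methine and should give the primary allylic alcohol with the alkene in place.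

Step 13
Reactants: 17 (2R,3S)-5-[(S)-1-acetoxyethyl]-2-(3-hydroxyprop-1-en-2-yl)-2,3-dihydrobenzofuran-3-yl 3-methylbutanoate
Product: 18 (2R,3S)-5-[(S)-1-acetoxyethyl]-2-(3-oxoprop-1-en-2-yl)-2,3-dihydrobenzofuran-3-yl 3-methylbutanoate (CNP0252902.2)
Conditions: activated MnO2 (15 equiv), CH2Cl2, rt
Reagents that add atoms: none
Why: MnO2 oxidation is selective for primary allylic alcohols and runs under neutral conditions, so the enal should form without loss of either ester or change at any stereocentre.

**Compound list**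

1 | propargyl alcohol (prop-2-yn-1-ol) | C#CCO | starting material
2 | dimethylaluminium (E)-3-(dimethylalumanyl)-2-methylprop-2-en-1-olate (alkenylalane) | C[Al](C)OC/C(C)=C/[Al](C)C | intermediate (not isolated)
3 | (E)-3-iodo-2-methylprop-2-en-1-ol | OC/C(C)=C/I | intermediate
4 | (E)-3-iodo-2-methylprop-2-en-1-yl acetate | CC(=O)OC/C(C)=C/I | intermediate
5 | 4-hydroxyacetophenone | CC(=O)c1ccc(O)cc1 | starting material
6 | 5-acetyl-2-hydroxybenzaldehyde | CC(=O)c1ccc(O)c(C=O)c1 | intermediate
7 | 1-[3-(1,3-dioxolan-2-yl)-4-hydroxyphenyl]ethan-1-one | CC(=O)c1ccc(O)c(C2OCCO2)c1 | intermediate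
8 | (E)-3-[4-acetyl-2-(1,3-dioxolan-2-yl)phenoxy]-2-methylprop-2-en-1-yl acetate | O1CCOC1c1cc(C(C)=O)ccc1O/C=C(\C)COC(C)=O | intermediate
9 | (E)-3-{2-(1,3-dioxolan-2-yl)-4-[(S)-1-hydroxyethyl]phenoxy}-2-methylprop-2-en-1-yl acetate | O1CCOC1c1cc([C@H](C)O)ccc1O/C=C(\C)COC(C)=O | intermediate
10 | (S)-1-{4-[(E)-3-acetoxy-2-methylprop-1-en-1-yloxy]-3-(1,3-dioxolan-2-yl)phenyl}ethyl acetate | O1CCOC1c1cc([C@H](C)OC(C)=O)ccc1O/C=C(\C)COC(C)=O | intermediate
11 | bis(pinacolato)diboron | CC1(C)OB(OC1(C)C)B1OC(C)(C)C(C)(C)O1 | starting material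
12 | (S)-1-{3-(1,3-dioxolan-2-yl)-4-[(E)-2-methyl-3-(4,4,5,5-tetramethyl-1,3,2-dioxaborolan-2-yl)prop-1-en-1-yloxy]phenyl}ethyl acetate | O1CCOC1c1cc([C@H](C)OC(C)=O)ccc1O/C=C(\C)CB1OC(C)(C)C(C)(C)O1 | intermediate
13 | (S)-1-{3-formyl-4-[(E)-2-methyl-3-(4,4,5,5-tetramethyl-1,3,2-dioxaborolan-2-yl)prop-1-en-1-yloxy]phenyl}ethyl acetate | O=Cc1cc([C@H](C)OC(C)=O)ccc1O/C=C(\C)CB1OC(C)(C)C(C)(C)O1 | intermediate
14 | (S)-1-{(2R,3S)-2-(prop-1-en-2-yl)-3-[(4,4,5,5-tetramethyl-1,3,2-dioxaborolan-2-yl)oxy]-2,3-dihydrobenzofuran-5-yl}ethyl acetate (pinacol borate of 15) | C=C(C)[C@H]1Oc2ccc([C@H](C)OC(C)=O)cc2[C@@H]1OB1OC(C)(C)C(C)(C)O1 | intermediate (not isolated)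
15 | (S)-1-[(2R,3S)-3-hydroxy-2-(prop-1-en-2-yl)-2,3-dihydrobenzofuran-5-yl]ethyl acetate | C=C(C)[C@H]1Oc2ccc([C@H](C)OC(C)=O)cc2[C@@H]1O | intermediate
16 | (2R,3S)-5-[(S)-1-acetoxyethyl]-2-(prop-1-en-2-yl)-2,3-dihydrobenzofuran-3-yl 3-methylbutanoate | C=C(C)[C@H]1Oc2ccc([C@H](C)OC(C)=O)cc2[C@@H]1OC(=O)CC(C)C | intermediate
17 | (2R,3S)-5-[(S)-1-acetoxyethyl]-2-(3-hydroxyprop-1-en-2-yl)-2,3-dihydrobenzofuran-3-yl 3-methylbutanoate | C=C(CO)[C@H]1Oc2ccc([C@H](C)OC(C)=O)cc2[C@@H]1OC(=O)CC(C)C | intermediate
18 | (2R,3S)-5-[(S)-1-acetoxyethyl]-2-(3-oxoprop-1-en-2-yl)-2,3-dihydrobenzofuran-3-yl 3-methylbutanoate | C=C(C=O)[C@H]1Oc2ccc([C@H](C)OC(C)=O)cc2[C@@H]1OC(=O)CC(C)C | target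

**Step count and risks**

Total steps: 13. Longest linear sequence: 11 steps (steps 3 to 13 from 4-hydroxyacetophenone; equally steps 1, 2 and 5 to 13 from propargyl alcohol).

Steps most likely to fail:

1. Step 10. The uncatalysed ring closure may compete with the catalysed one, so that the ring centres form without control relative to the remote benzylic centre and both trans diastereomers arise. The fallback sets out from 13 and comes back at 16. The aldehyde is allowed to close without catalyst (toluene, 0 °C to rt), which by the same chair should give only trans products: borate 14 together with its ring-enantiomeric (2S,3R) pinacol borate F1. Work-up with aq. NaHCO3 gives 15 and (S)-1-[(2S,3R)-3-hydroxy-2-(prop-1-en-2-yl)-2,3-dihydrobenzofuran-5-yl]ethyl acetate F2. The mixture is acylated with 3-methylbutanoic anhydride (0.6 equiv) under (R)-benzotetramisole catalysis (i-Pr2NEt, CHCl3, 0 °C), the established acyl-transfer resolution of benzylic alcohols; the catalyst enantiomer that esterifies the (3S)-carbinol is the one retained. Ester 16 is separated from unreacted F2 by chromatography, and the route continues from 16.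

2. Step 9. Acid may cleave the aryl enol ether or cause protodeboronation during acetal hydrolysis, and the freed aldehyde may cyclise before it reaches the catalyst. The fallback sets out from 10 and comes back at 13. The acetal is hydrolysed while no boron is present (PPTS, acetone/H2O, rt) to (E)-3-{4-[(S)-1-acetoxyethyl]-2-formylphenoxy}-2-methylprop-2-en-1-yl acetate F3. NaBH4 (MeOH/THF, −40 °C) reduces only the aldehyde to (E)-3-{4-[(S)-1-acetoxyethyl]-2-(hydroxymethyl)phenoxy}-2-methylprop-2-en-1-yl acetate F4. The allylic acetate is borylated as in step 8 (11, Pd2(dba)3, DMSO, 50 °C) to (S)-1-{3-(hydroxymethyl)-4-[(E)-2-methyl-3-(4,4,5,5-tetramethyl-1,3,2-dioxaborolan-2-yl)prop-1-en-1-yloxy]phenyl}ethyl acetate F5, which cannot cyclise because it has no carbonyl group. Swern oxidation ((COCl)2, DMSO, CH2Cl2, −78 °C; i-Pr2NEt) then delivers 13 at −78 °C under non-acidic conditions, and the cold extract goes into step 10.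

3. Step 12. The ene reaction may also attack the ring C2–H, the product may over-oxidise, and the acidic selenium medium may promote loss of the C3 ester with aromatisation to the benzofuran. The fallback sets out from 16 and comes back at 18. The Schenck ene reaction with singlet oxygen (O2, hν, tetraphenylporphyrin, CH2Cl2, 0 °C) converts the isopropenyl group into the rearranged primary allylic hydroperoxide, (2R,3S)-5-[(S)-1-acetoxyethyl]-2-(3-hydroperoxyprop-1-en-2-yl)-2,3-dihydrobenzofuran-3-yl 3-methylbutanoate F6. Kornblum–DeLaMare-type dehydration (Ac2O, pyridine, DMAP, 0 °C) gives the enal 18 directly, so the target is reached without passing through 17.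

Further compounds
F1 | step 10 | (S)-1-{(2S,3R)-2-(prop-1-en-2-yl)-3-[(4,4,5,5-tetramethyl-1,3,2-dioxaborolan-2-yl)oxy]-2,3-dihydrobenzofuran-5-yl}ethyl acetate | C=C(C)[C@@H]1Oc2ccc([C@H](C)OC(C)=O)cc2[C@H]1OB1OC(C)(C)C(C)(C)O1
F2 | step 10 | (S)-1-[(2S,3R)-3-hydroxy-2-(prop-1-en-2-yl)-2,3-dihydrobenzofuran-5-yl]ethyl acetate | C=C(C)[C@@H]1Oc2ccc([C@H](C)OC(C)=O)cc2[C@H]1O
F3 | step 9 | (E)-3-{4-[(S)-1-acetoxyethyl]-2-formylphenoxy}-2-methylprop-2-en-1-yl acetate | O=Cc1cc([C@H](C)OC(C)=O)ccc1O/C=C(\C)COC(C)=O
F4 | step 9 | (E)-3-{4-[(S)-1-acetoxyethyl]-2-(hydroxymethyl)phenoxy}-2-methylprop-2-en-1-yl acetate | OCc1cc([C@H](C)OC(C)=O)ccc1O/C=C(\C)COC(C)=O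
F5 | step 9 | (S)-1-{3-(hydroxymethyl)-4-[(E)-2-methyl-3-(4,4,5,5-tetramethyl-1,3,2-dioxaborolan-2-yl)prop-1-en-1-yloxy]phenyl}ethyl acetate | OCc1cc([C@H](C)OC(C)=O)ccc1O/C=C(\C)CB1OC(C)(C)C(C)(C)O1
F6 | step 12 | (2R,3S)-5-[(S)-1-acetoxyethyl]-2-(3-hydroperoxyprop-1-en-2-yl)-2,3-dihydrobenzofuran-3-yl 3-methylbutanoate | C=C(COO)[C@H]1Oc2ccc([C@H](C)OC(C)=O)cc2[C@@H]1OC(=O)CC(C)C
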